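Readings and results stem from a simulated flask for substances that don't exist, noise included.

The north-west run has converted 77.9 % of its substrates by 4.00 d and the south-east run 72.2 % by 4.00 d, yet the north-west run carries 1.50 times the free catalyst and twice the substrate.

| flask | left-handed substrate | right-handed substrate | gas | free catalyst | racemization catalyst | remark | time |
|---|---|---|---|---|---|---|---|
| south-east | 0.75 M | 0.75 M | 200 mM (held) | 38 mM | 75 mM | run made earlier |  |
| east | 1.1 M | 1.1 M | 200 mM (held) | 38 mM | 75 mM | run made earlier |  |
| north-west | 1.5 M | 1.5 M | 200 mM (held) | 57 mM | 75 mM | run made earlier |  |
| flask | 1.5 M | 1.5 M | 200 mM (held) | 38 mM | 75 mM |  | 4.0 d |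

| run | time / d | left-handed product / % | right-handed product / % | left-handed substrate / % |
|---|---|---|---|---|
| south-east | 0.625 | 11.8 | 3.8 | 39.9 |
| south-east | 1.25 | 21.6 | 9.3 | 30.5 |
| south-east | 2.08 | 34.5 | 14.6 | 22.3 |
| south-east | 2.50 | 38.2 | 16.7 | 19.0 |
| south-east | 3.00 | 43.4 | 20.1 | 15.7 |
| south-east | 4.00 | 50.2 | 22.0 | 10.6 |
| east | 0.333 | 4.8 | 2.3 | 45.6 |
| east | 0.500 | 8.4 | 3.3 | 42.4 |
| east | 0.833 | 13.6 | 6.0 | 37.4 |
| east | 1.67 | 26.6 | 10.6 | 28.4 |
| east | 2.50 | 36.0 | 14.4 | 21.4 |
| east | 4.00 | 48.6 | 22.5 | 11.5 |
| north-west | 0.333 | 5.9 | 1.9 | 44.1 |
| north-west | 1.04 | 18.0 | 8.0 | 32.9 |
| north-west | 1.67 | 29.1 | 12.3 | 25.7 |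
| north-west | 3.00 | 45.5 | 19.8 | 14.2 |
| north-west | 4.00 | 53.7 | 24.2 | 8.5 |

(each reading ± 0.5 percentage points)

* left-handed product and right-handed product together, in percent of the left-handed substrate and right-handed substrate charged together, at 4.0 d
* excess of left-handed product over right-handed product in the product at 4.0 d
* whether the exchange between left-handed substrate and right-handed substrate keeps pace with the reaction: how far the product's excess at 4.0 d gets from its value without exchange to its value with instant exchange (above 80 % keeps pace, below 20 % hardly takes part, else lags behind)

- free catalyst is single-handed; left-handed substrate and right-handed substrate are mirror images of each other, charged as a racemate, each of them at the stated concentration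
- at the start none of partner is dissolved
- on the list of suspects stand: partner + free catalyst + left-handed substrate -> free catalyst + left-handed product; partner + free catalyst + right-handed substrate -> free catalyst + right-handed product; left-handed substrate + racemization catalyst <-> right-handed substrate + racemization catalyst; racemization catalyst -> spent catalyst; gas <-> partner
- an excess is the difference of the two amounts in percent of their sum
- an excess is below zero if the other one leads

In the first instants the flask holds no partner, and both product steps wait for gas to dissolve. Then free catalyst, which each step hands back, stays at its charge, and partner follows the level where its supply from gas nearly meets its use, a quasi-steady level that climbs as the substrates fall. In this middle stretch the substrates decay in roughly pseudo-first-order fashion, and two delays add: one shrinks as free catalyst grows, the other grows with the substrate load.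

Reckoned from the fraction left, the time in which remaining substrate shrinks by the factor e is 3.12 d in the south-east run and 2.65 d in the north-west run. These two readings split into a catalyst part of 2.70 d at 38 mM and a gas part of 0.850 d at 1.5 M of each substrate, the first being larger. The east run, kept out of that split, is then due 3.32 d and reads 3.22 d. The flask joins the south-east catalyst charge to the north-west load, so its clearing time, the time in which its remaining substrate shrinks by the factor e, is 3.55 d, and by 4.0 d it has converted 67.6 %.

Towards the end the substrates stay lopsided. In the south-east run at 4.00 d, left-handed product and left-handed substrate together stand 11 percentage points above half of the charge, so exchange has carried substrate across. Yet left-handed substrate, at 10.6 %, still stands below the right-handed 17.2 %. The reckoning here therefore takes the south-east excess of 39.1 % for the flask and says that exchange lags behind.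

The forecast, holding that “gas supply (partner) starts to limit the rate”, gives 67.5 %, 39 % and lags behind.

The flask gives 67.0 % and an excess of 39.7 %, and exchange lags behind, getting 61 % of the way to its instant value.

    partner + free catalyst + left-handed substrate → free catalyst + left-handed product (k = 0.0601 L² mol⁻² min⁻¹)
    partner + free catalyst + right-handed substrate → free catalyst + right-handed product (k = 0.0215 L² mol⁻² min⁻¹)
    left-handed substrate + racemization catalyst ⇌ right-handed substrate + racemization catalyst, rate k3*[racemization catalyst]*[left-handed substrate] forward; the back reaction follows from the equilibrium constant (k = 0.00557 L mol⁻¹ min⁻¹)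
    racemization catalyst → spent catalyst (k = 6.93 × 10⁻⁵ min⁻¹)
    gas ⇌ partner, rate k5*(csat - [partner]) (kL = 0.00545 min⁻¹)

That conversion means a clearing time of 3.60 d in the flask. At 4.00 d partner is made 1.03 times as fast as it is used. With free catalyst at 0.0095 M, a quarter of the flask's charge, the catalyst part grows to 10.8 d and the clearing time to 11.6 d, which means 29.2 % converted; that neighbour flask gives 30.5 %.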